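**Retrosynthetic overview**
- Last step: face-selective epoxidation of the strained (E)-C4=C5 alkene of the peroxide-bearing diene, the same logic as caryophyllene to caryophyllene oxide.
- 1,2-Dioxin-3-ol: perhydrolysis (inversion at the tertiary carbon) of a (Z)-γ,δ-epoxy enone followed by peroxyhemiketalisation; the enone comes from a C12 aldehyde and (S)-2-ethynyl-2-methyloxirane.
- Nine-membered ring: B-alkyl Suzuki macrocyclisation forming C5–C6 from an (E)-vinyl iodide and a vinyl carbinol; the C8 carbinol then becomes ketone and exocyclic methylene.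
- Cyclobutane with C1 and quaternary C11: proposed catalytic enantioselective keteniminium–alkene [2+2] of an (E)-trisubstituted allyl silyl ether with a terminal ynamide as ketene surrogate, then one-carbon homologation at C9.
- Ring order: cyclobutane, then cyclononene, then 1,2-dioxine, then oxirane; the acyclic precursor comes from pent-4-yn-1-ol by carboalumination and (E)-selective Wittig olefination.

Assumption: caryophyllane numbering is used for the core (C1 and C9 ring fusion, C4=C5, C8 bearing the exocyclic methylene, C10 the cyclobutane CH2, C11 quaternary, C12–C15 side chain); the terminal ynamide coupling reagent and (S)-2-methylglycidol are taken as purchasable.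

**Route**

Step 1
Reactants: 1 pent-4-yn-1-ol
Product: 3 (E)-5-iodo-4-methylpent-4-en-1-ol, via alkenylalane 2 (not isolated)
Conditions: AlMe3 (3 equiv), Cp2ZrCl2 (0.25 equiv), CH2Cl2, 0 to 23 °C; then I2, THF, −30 to 0 °C; aq. K2CO3 work-up
Reagents that add atoms: trimethylaluminium (C[Al](C)C); iodine (II)
Why: Zirconium-catalysed Negishi carboalumination adds methyl and aluminium syn across the terminal alkyne with aluminium at the terminus, and iodinolysis with retention gives only the (E)-iodoalkene.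

Step 2
Reactants: 3 (E)-5-iodo-4-methylpent-4-en-1-ol
Product: 4 (E)-5-iodo-4-methylpent-4-enal
Conditions: Dess–Martin periodinane, CH2Cl2, 0 to 23 °C
Reagents that add atoms: none
Why: Dess–Martin oxidation of a primary alcohol stops at the aldehyde and does not touch the vinyl iodide.

Step 3
Reactants: 4 (E)-5-iodo-4-methylpent-4-enal; 5 ethyl 2-(triphenyl-λ5-phosphanylidene)propanoate
Product: 6 ethyl (2E,6E)-7-iodo-2,6-dimethylhepta-2,6-dienoate
Conditions: CH2Cl2, 23 °C
Reagents that add atoms: none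
Why: Wittig olefination with a stabilised α-methyl ylide gives the (E)-trisubstituted enoate, fixing the alkene geometry that later becomes the relative configuration of C1 and C11.

Step 4
Reactants: 6 ethyl (2E,6E)-7-iodo-2,6-dimethylhepta-2,6-dienoate
Product: 7 (2E,6E)-7-iodo-2,6-dimethylhepta-2,6-dien-1-ol
Conditions: i-Bu2AlH (2.5 equiv), CH2Cl2, −78 °C; aq. potassium sodium tartrate
Reagents that add atoms: none
Why: 1,2-Reduction of the enoate by the aluminium hydride gives the allylic alcohol without changing either alkene geometry.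

Step 5
Reactants: 7 (2E,6E)-7-iodo-2,6-dimethylhepta-2,6-dien-1-ol
Product: 8 tert-butyl{[(2E,6E)-7-iodo-2,6-dimethylhepta-2,6-dien-1-yl]oxy}diphenylsilane
Conditions: t-BuPh2SiCl, imidazole, DMF, 23 °C
Reagents that add atoms: tert-butyl(chloro)diphenylsilane (CC(C)(C)[Si](Cl)(c1ccccc1)c1ccccc1)
Why: Standard silylation gives a bulky, acid-stable silyl ether that masks the C12 oxygen and keeps it from interfering with the cationic step that follows.

Step 6
Reactants: 8 tert-butyl{[(2E,6E)-7-iodo-2,6-dimethylhepta-2,6-dien-1-yl]oxy}diphenylsilane; 9 N-ethynyl-N,4-dimethylbenzenesulfonamide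
Product: 11 (2R,3S)-3-[(tert-butyldiphenylsilyloxy)methyl]-2-[(E)-4-iodo-3-methylbut-3-en-1-yl]-3-methylcyclobutan-1-one, via cyclobutenyl sulfonamide 10 (not isolated)
Conditions: 9 (1.5 equiv, slow addition), chiral imidodiphosphorimidate Brønsted acid built from two like-handed 3,3'-bis[3,5-bis(trifluoromethyl)phenyl]-1,1'-bi-2-naphthol units with N-trifluoromethanesulfonyl groups (5 mol %; used as whichever enantiomer delivers (2R,3S)-11, with a model run to show the sense of induction), 4 Å MS, CH2Cl2, −40 °C; then 1 M aq. HCl, THF, 23 °C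
Reagents that add atoms: water (O)
Why: Proposed new method: the confined chiral acid protonates the terminal ynamide at carbon to give an N-sulfonyl keteniminium ion paired with the chiral anion; the electron-richer trisubstituted alkene (the iodoalkene is deactivated) attacks the central keteniminium carbon through C1 so that charge builds at tertiary C11, and closure of the enamide carbon onto C11 in a concerted asynchronous, alkene-suprafacial [2+2] turns the (E) geometry into the cis relationship of the C1 chain and the C11 methyl while the anion pocket selects the alkene face and so sets C1 and quaternary C11 together; proton loss from the cyclobutaniminium ion to the next ynamide turns the acid over and leaves enamide 10, which is hydrolysed on work-up; the closest known reaction types are the stoichiometric, auxiliary-controlled keteniminium–alkene [2+2] cycloaddition and Brønsted-acid activation of ynamides.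

Step 7
Reactants: 11 (2R,3S)-3-[(tert-butyldiphenylsilyloxy)methyl]-2-[(E)-4-iodo-3-methylbut-3-en-1-yl]-3-methylcyclobutan-1-one
Product: 12 (2R,3S)-3-[(tert-butyldiphenylsilyloxy)methyl]-2-[(E)-4-iodo-3-methylbut-3-en-1-yl]-1-(methoxymethylidene)-3-methylcyclobutane (enol ether E/Z mixture)
Conditions: MeOCH2PPh3Cl, KN(SiMe3)2, THF, −78 to 0 °C
Reagents that add atoms: (methoxymethyl)triphenylphosphonium chloride (COC[P+](c1ccccc1)(c1ccccc1)c1ccccc1.[Cl-])
Why: Wittig methoxymethylenation homologates the strained, electrophilic cyclobutanone by one carbon, and the adjacent stereocentre is already the thermodynamically preferred epimer (chain anti to the silyloxymethyl group) so the basic ylide does not erode it.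

Step 8
Reactants: 12 (2R,3S)-3-[(tert-butyldiphenylsilyloxy)methyl]-2-[(E)-4-iodo-3-methylbut-3-en-1-yl]-1-(methoxymethylidene)-3-methylcyclobutane
Product: 14 (1R,2S,3S)-3-[(tert-butyldiphenylsilyloxy)methyl]-2-[(E)-4-iodo-3-methylbut-3-en-1-yl]-3-methylcyclobutane-1-carbaldehyde, via cis aldehyde 13 (not isolated)
Conditions: 2 M aq. HCl, THF, 23 °C; then DBU (0.2 equiv), CH2Cl2, 23 °C
Reagents that add atoms: water (O)
Why: Acid hydrolysis of the enol ether gives the aldehyde mainly as the kinetic cis isomer, and amine-catalysed enolisation equilibrates it to the trans-1,2 (cis-1,3) aldehyde, which sets the ring-fusion centre C9 under thermodynamic control.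

Step 9
Reactants: 14 (1R,2S,3S)-3-[(tert-butyldiphenylsilyloxy)methyl]-2-[(E)-4-iodo-3-methylbut-3-en-1-yl]-3-methylcyclobutane-1-carbaldehyde
Product: 15 1-{(1R,2S,3S)-3-[(tert-butyldiphenylsilyloxy)methyl]-2-[(E)-4-iodo-3-methylbut-3-en-1-yl]-3-methylcyclobutyl}prop-2-en-1-ol (mixture of carbinol epimers)
Conditions: CH2=CHMgBr, THF, −78 °C; aq. NH4Cl
Reagents that add atoms: vinylmagnesium bromide (C=C[Mg]Br)
Why: Grignard 1,2-addition to the aldehyde installs C7 and C6, and the unselective carbinol centre is removed later by oxidation to the C8 ketone.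

Step 10
Reactants: 15 1-{(1R,2S,3S)-3-[(tert-butyldiphenylsilyloxy)methyl]-2-[(E)-4-iodo-3-methylbut-3-en-1-yl]-3-methylcyclobutyl}prop-2-en-1-ol
Product: 16 triethylsilyl ether of 15 (mixture of carbinol epimers)
Conditions: Et3SiOTf, 2,6-lutidine, CH2Cl2, −78 °C
Reagents that add atoms: triethylsilyl trifluoromethanesulfonate (CC[Si](CC)(CC)OS(=O)(=O)C(F)(F)F)
Why: Silylation protects the allylic alcohol from the borane with a group that can later be removed selectively in the presence of the tert-butyldiphenylsilyl ether.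

Step 11
Reactants: 16 triethylsilyl ether of 15
Product: 18 (1S,4E,9R,11S)-11-[(tert-butyldiphenylsilyloxy)methyl]-4,11-dimethyl-8-(triethylsilyloxy)bicyclo[7.2.0]undec-4-ene (C8 epimers), via alkylborane 17 (not isolated)
Conditions: 9-BBN, THF, 23 °C; then slow addition to PdCl2(dppf) (15 mol %), AsPh3, Cs2CO3, THF/DMF/H2O, 50 °C, 2 mM
Reagents that add atoms: none
Why: 9-BBN hydroborates only the monosubstituted vinyl group (anti-Markovnikov), and the intramolecular B-alkyl Suzuki–Miyaura coupling with the (E)-vinyl iodide under high dilution closes the nine-membered ring with retention of alkene geometry on a ring fusion that is already trans.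

Step 12
Reactants: 18 (1S,4E,9R,11S)-11-[(tert-butyldiphenylsilyloxy)methyl]-4,11-dimethyl-8-(triethylsilyloxy)bicyclo[7.2.0]undec-4-ene
Product: 19 (1S,4E,9R,11S)-11-[(tert-butyldiphenylsilyloxy)methyl]-4,11-dimethylbicyclo[7.2.0]undec-4-en-8-ol (C8 epimers)
Conditions: pyridinium p-toluenesulfonate (0.1 equiv), MeOH/CH2Cl2, 0 to 23 °C
Reagents that add atoms: none
Why: Mild acid methanolysis cleaves the triethylsilyl ether selectively and leaves the bulkier diphenylsilyl ether and the strained alkene intact.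

Step 13
Reactants: 19 (1S,4E,9R,11S)-11-[(tert-butyldiphenylsilyloxy)methyl]-4,11-dimethylbicyclo[7.2.0]undec-4-en-8-ol
Product: 20 (1S,4E,9R,11S)-11-[(tert-butyldiphenylsilyloxy)methyl]-4,11-dimethylbicyclo[7.2.0]undec-4-en-8-one
Conditions: Dess–Martin periodinane, CH2Cl2, 23 °C
Reagents that add atoms: none
Why: Dess–Martin oxidation converges both carbinol epimers to one ketone, and the adjacent C9 centre stays trans-fused because that is the thermodynamically preferred ring fusion of the (E)-cyclononenone.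

Step 14
Reactants: 20 (1S,4E,9R,11S)-11-[(tert-butyldiphenylsilyloxy)methyl]-4,11-dimethylbicyclo[7.2.0]undec-4-en-8-one
Product: 21 tert-butyl{[(1S,4E,9R,11S)-4,11-dimethyl-8-methylidenebicyclo[7.2.0]undec-4-en-11-yl]methoxy}diphenylsilane
Conditions: Ph3PCH3Br, KOt-Bu, toluene, 0 to 60 °C
Reagents that add atoms: methyltriphenylphosphonium bromide (C[P+](c1ccccc1)(c1ccccc1)c1ccccc1.[Br-])
Why: Wittig methylenation installs the exocyclic C8 methylene as in classical caryophyllene syntheses, and any enolisation returns the favoured trans ring fusion.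

Step 15
Reactants: 21 tert-butyl{[(1S,4E,9R,11S)-4,11-dimethyl-8-methylidenebicyclo[7.2.0]undec-4-en-11-yl]methoxy}diphenylsilane
Product: 22 [(1S,4E,9R,11S)-4,11-dimethyl-8-methylidenebicyclo[7.2.0]undec-4-en-11-yl]methanol
Conditions: Bu4NF, THF, 23 to 40 °C; aq. NH4Cl
Reagents that add atoms: none
Why: Fluoride-mediated desilylation frees the neopentyl alcohol in a molecule that has no base- or fluoride-sensitive group.

Step 16
Reactants: 22 [(1S,4E,9R,11S)-4,11-dimethyl-8-methylidenebicyclo[7.2.0]undec-4-en-11-yl]methanol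
Product: 23 (1S,4E,9R,11S)-4,11-dimethyl-8-methylidenebicyclo[7.2.0]undec-4-ene-11-carbaldehyde
Conditions: Dess–Martin periodinane, CH2Cl2, 0 to 23 °C
Reagents that add atoms: none
Why: Dess–Martin oxidation gives the aldehyde on quaternary C11, which has no α-hydrogen and therefore cannot epimerise.

Step 17
Reactants: 24 [(2S)-2-methyloxiran-2-yl]methanol
Product: 25 (2R)-2-methyloxirane-2-carbaldehyde
Conditions: Dess–Martin periodinane, CH2Cl2, 0 °C; filtered solution used directly
Reagents that add atoms: none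
Why: Dess–Martin oxidation under neutral conditions gives the volatile epoxy aldehyde, whose quaternary stereocentre cannot epimerise (the descriptor changes only through priorities).

Step 18
Reactants: 25 (2R)-2-methyloxirane-2-carbaldehyde
Product: 26 (2S)-2-ethynyl-2-methyloxirane
Conditions: dimethyl (1-diazo-2-oxopropyl)phosphonate, K2CO3, MeOH/CH2Cl2, 0 to 23 °C; distilled into Et2O
Reagents that add atoms: dimethyl (1-diazo-2-oxopropyl)phosphonate (CC(=O)C(=[N+]=[N-])P(=O)(OC)OC)
Why: Seyferth–Gilbert homologation under Ohira–Bestmann conditions converts the aldehyde into the terminal alkyne without touching the epoxide stereocentre.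

Step 19
Reactants: 23 (1S,4E,9R,11S)-4,11-dimethyl-8-methylidenebicyclo[7.2.0]undec-4-ene-11-carbaldehyde; 26 (2S)-2-ethynyl-2-methyloxirane
Product: 28 1-[(1S,4E,9R,11S)-4,11-dimethyl-8-methylidenebicyclo[7.2.0]undec-4-en-11-yl]-3-[(2S)-2-methyloxiran-2-yl]prop-2-yn-1-ol (C12 epimers), via lithium acetylide 27 (not isolated)
Conditions: 26, n-BuLi, THF, −78 °C; then 23, −78 to −20 °C; aq. NH4Cl
Reagents that add atoms: none
Why: Acetylide addition to the non-enolisable neopentyl aldehyde joins the two fragments, and the unselective carbinol centre is removed by the next oxidation.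

Step 20
Reactants: 28 1-[(1S,4E,9R,11S)-4,11-dimethyl-8-methylidenebicyclo[7.2.0]undec-4-en-11-yl]-3-[(2S)-2-methyloxiran-2-yl]prop-2-yn-1-ol
Product: 29 1-[(1S,4E,9R,11S)-4,11-dimethyl-8-methylidenebicyclo[7.2.0]undec-4-en-11-yl]-3-[(2S)-2-methyloxiran-2-yl]prop-2-yn-1-one
Conditions: Dess–Martin periodinane, CH2Cl2, 0 °C
Reagents that add atoms: none
Why: Dess–Martin oxidation of the propargylic alcohol gives the ynone under neutral conditions that spare the epoxide and the strained alkene.

Step 21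
Reactants: 29 1-[(1S,4E,9R,11S)-4,11-dimethyl-8-methylidenebicyclo[7.2.0]undec-4-en-11-yl]-3-[(2S)-2-methyloxiran-2-yl]prop-2-yn-1-one
Product: 30 (2Z)-1-[(1S,4E,9R,11S)-4,11-dimethyl-8-methylidenebicyclo[7.2.0]undec-4-en-11-yl]-3-[(2S)-2-methyloxiran-2-yl]prop-2-en-1-one
Conditions: H2 (1 atm), Pd/CaCO3 poisoned with Pb(OAc)2, quinoline, EtOAc, 0 °C
Reagents that add atoms: none
Why: Semi-hydrogenation over lead-poisoned palladium adds hydrogen syn to the alkyne only, giving the (Z)-enone needed for six-membered ring closure while the trisubstituted and 1,1-disubstituted alkenes are left alone.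

Step 22
Reactants: 30 (2Z)-1-[(1S,4E,9R,11S)-4,11-dimethyl-8-methylidenebicyclo[7.2.0]undec-4-en-11-yl]-3-[(2S)-2-methyloxiran-2-yl]prop-2-en-1-one
Product: 32 (3R,6R)-3-[(1S,4E,9R,11S)-4,11-dimethyl-8-methylidenebicyclo[7.2.0]undec-4-en-11-yl]-6-(hydroxymethyl)-6-methyl-3,6-dihydro-1,2-dioxin-3-ol, via hydroperoxy enone 31 (not isolated)
Conditions: anhydrous H2O2 in Et2O (10 equiv), H3PMo12O40 (3 mol %), Et2O, 0 °C
Reagents that add atoms: hydrogen peroxide (OO)
Why: Acid-catalysed perhydrolysis of the 2,2-disubstituted epoxide occurs at the tertiary allylic carbon with inversion (borderline SN2, possibly delivered 6-exo from the ketone perhydrate), which sets the quaternary peroxide carbon as (R) and frees the CH2OH group; the (Z)-γ-hydroperoxy enone then closes spontaneously to the peroxyhemiketal, whose hemiketal centre equilibrates by ring–chain tautomerism to the (3R) anomer of the target (hydroxyl pseudo-axial, cyclobutyl and CH2OH pseudo-equatorial), the minor anomer being recycled by re-equilibration.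

Step 23
Reactants: 32 (3R,6R)-3-[(1S,4E,9R,11S)-4,11-dimethyl-8-methylidenebicyclo[7.2.0]undec-4-en-11-yl]-6-(hydroxymethyl)-6-methyl-3,6-dihydro-1,2-dioxin-3-ol
Product: 33 (3R,6R)-3-[(1S,4S,5S,9R,11S)-4,5-epoxy-4,11-dimethyl-8-methylidenebicyclo[7.2.0]undecan-11-yl]-6-(hydroxymethyl)-6-methyl-3,6-dihydro-1,2-dioxin-3-ol (target CNP0273942.1)
Conditions: dimethyldioxirane (1.05 equiv), acetone, −40 to −20 °C
Reagents that add atoms: dimethyldioxirane (CC1(C)OO1)
Why: Electrophilic dioxirane epoxidation picks the strained (E)-trisubstituted ring alkene over the exocyclic methylene and the electron-poor dioxine alkene, and attack on the exposed outer face of the dominant ring conformers gives the caryophyllene-oxide-type (4S,5S) epoxide as the major, separable diastereomer (about 4:1 expected by analogy with caryophyllene).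

**Compound list**

1 | pent-4-yn-1-ol | C#CCCCO | starting material
2 | dimethyl[(E)-5-(dimethylalumanyloxy)-2-methylpent-1-en-1-yl]alumane | C[Al](C)/C=C(\C)CCCO[Al](C)C | intermediate
3 | (E)-5-iodo-4-methylpent-4-en-1-ol | OCCC/C(C)=C/I | intermediate
4 | (E)-5-iodo-4-methylpent-4-enal | O=CCC/C(C)=C/I | intermediate
5 | ethyl 2-(triphenyl-λ5-phosphanylidene)propanoate | CCOC(=O)C(C)=P(c1ccccc1)(c1ccccc1)c1ccccc1 | starting material
6 | ethyl (2E,6E)-7-iodo-2,6-dimethylhepta-2,6-dienoate | CCOC(=O)/C(C)=C/CC/C(C)=C/I | intermediate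
7 | (2E,6E)-7-iodo-2,6-dimethylhepta-2,6-dien-1-ol | OC/C(C)=C/CC/C(C)=C/I | intermediate
8 | tert-butyl{[(2E,6E)-7-iodo-2,6-dimethylhepta-2,6-dien-1-yl]oxy}diphenylsilane | CC(C)(C)[Si](OC/C(C)=C/CC/C(C)=C/I)(c1ccccc1)c1ccccc1 | intermediate
9 | N-ethynyl-N,4-dimethylbenzenesulfonamide | C#CN(C)S(=O)(=O)c1ccc(C)cc1 | starting material
10 | N-{(3S,4R)-3-[(tert-butyldiphenylsilyloxy)methyl]-4-[(E)-4-iodo-3-methylbut-3-en-1-yl]-3-methylcyclobut-1-en-1-yl}-N,4-dimethylbenzenesulfonamide | I/C=C(C)/CC[C@H]2C(N(C)S(=O)(=O)c3ccc(C)cc3)=C[C@]2(C)CO[Si](c1ccccc1)(c1ccccc1)C(C)(C)C | intermediate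
11 | (2R,3S)-3-[(tert-butyldiphenylsilyloxy)methyl]-2-[(E)-4-iodo-3-methylbut-3-en-1-yl]-3-methylcyclobutan-1-one | I/C=C(C)/CC[C@H]2C(=O)C[C@]2(C)CO[Si](c1ccccc1)(c1ccccc1)C(C)(C)C | intermediate
12 | (2R,3S)-3-[(tert-butyldiphenylsilyloxy)methyl]-2-[(E)-4-iodo-3-methylbut-3-en-1-yl]-1-(methoxymethylidene)-3-methylcyclobutane (enol ether E/Z mixture) | I/C=C(C)/CC[C@H]2C(=COC)C[C@]2(C)CO[Si](c1ccccc1)(c1ccccc1)C(C)(C)C | intermediate
13 | (1S,2S,3S)-3-[(tert-butyldiphenylsilyloxy)methyl]-2-[(E)-4-iodo-3-methylbut-3-en-1-yl]-3-methylcyclobutane-1-carbaldehyde (cis aldehyde) | I/C=C(C)/CC[C@H]2[C@@H](C=O)C[C@]2(C)CO[Si](c1ccccc1)(c1ccccc1)C(C)(C)C | intermediate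
14 | (1R,2S,3S)-3-[(tert-butyldiphenylsilyloxy)methyl]-2-[(E)-4-iodo-3-methylbut-3-en-1-yl]-3-methylcyclobutane-1-carbaldehyde (trans aldehyde) | I/C=C(C)/CC[C@H]2[C@H](C=O)C[C@]2(C)CO[Si](c1ccccc1)(c1ccccc1)C(C)(C)C | intermediate
15 | 1-{(1R,2S,3S)-3-[(tert-butyldiphenylsilyloxy)methyl]-2-[(E)-4-iodo-3-methylbut-3-en-1-yl]-3-methylcyclobutyl}prop-2-en-1-ol (carbinol epimers) | I/C=C(C)/CC[C@H]2[C@H](C(O)C=C)C[C@]2(C)CO[Si](c1ccccc1)(c1ccccc1)C(C)(C)C | intermediate
16 | triethylsilyl ether of 15 (carbinol epimers) | I/C=C(C)/CC[C@H]2[C@H](C(O[Si](CC)(CC)CC)C=C)C[C@]2(C)CO[Si](c1ccccc1)(c1ccccc1)C(C)(C)C | intermediate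
17 | B-alkyl-9-borabicyclo[3.3.1]nonane from hydroboration of the vinyl group of 16 | I/C=C(C)/CC[C@H]2[C@H](C(O[Si](CC)(CC)CC)CCB3C4CCCC3CCC4)C[C@]2(C)CO[Si](c1ccccc1)(c1ccccc1)C(C)(C)C | intermediate
18 | (1S,4E,9R,11S)-11-[(tert-butyldiphenylsilyloxy)methyl]-4,11-dimethyl-8-(triethylsilyloxy)bicyclo[7.2.0]undec-4-ene (C8 epimers) | CC[Si](CC)(CC)OC1CC/C=C(C)/CC[C@H]2[C@H]1C[C@]2(C)CO[Si](c1ccccc1)(c1ccccc1)C(C)(C)C | intermediate
19 | (1S,4E,9R,11S)-11-[(tert-butyldiphenylsilyloxy)methyl]-4,11-dimethylbicyclo[7.2.0]undec-4-en-8-ol (C8 epimers) | OC1CC/C=C(C)/CC[C@H]2[C@H]1C[C@]2(C)CO[Si](c1ccccc1)(c1ccccc1)C(C)(C)C | intermediate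
20 | (1S,4E,9R,11S)-11-[(tert-butyldiphenylsilyloxy)methyl]-4,11-dimethylbicyclo[7.2.0]undec-4-en-8-one | O=C1CC/C=C(C)/CC[C@H]2[C@H]1C[C@]2(C)CO[Si](c1ccccc1)(c1ccccc1)C(C)(C)C | intermediate
21 | tert-butyl{[(1S,4E,9R,11S)-4,11-dimethyl-8-methylidenebicyclo[7.2.0]undec-4-en-11-yl]methoxy}diphenylsilane | C=C1CC/C=C(C)/CC[C@H]2[C@H]1C[C@]2(C)CO[Si](c1ccccc1)(c1ccccc1)C(C)(C)C | intermediate
22 | [(1S,4E,9R,11S)-4,11-dimethyl-8-methylidenebicyclo[7.2.0]undec-4-en-11-yl]methanol | C=C1CC/C=C(C)/CC[C@H]2[C@H]1C[C@]2(C)CO | intermediate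
23 | (1S,4E,9R,11S)-4,11-dimethyl-8-methylidenebicyclo[7.2.0]undec-4-ene-11-carbaldehyde | C=C1CC/C=C(C)/CC[C@H]2[C@H]1C[C@]2(C)C=O | intermediate
24 | [(2S)-2-methyloxiran-2-yl]methanol | OC[C@@]1(C)CO1 | starting material
25 | (2R)-2-methyloxirane-2-carbaldehyde | O=C[C@@]1(C)CO1 | intermediate
26 | (2S)-2-ethynyl-2-methyloxirane | C#C[C@@]1(C)CO1 | intermediate
27 | lithium [(2S)-2-methyloxiran-2-yl]acetylide | [Li]C#C[C@@]1(C)CO1 | intermediate
28 | 1-[(1S,4E,9R,11S)-4,11-dimethyl-8-methylidenebicyclo[7.2.0]undec-4-en-11-yl]-3-[(2S)-2-methyloxiran-2-yl]prop-2-yn-1-ol (C12 epimers) | C=C1CC/C=C(C)/CC[C@H]2[C@H]1C[C@]2(C)C(O)C#C[C@@]1(C)CO1 | intermediate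
29 | 1-[(1S,4E,9R,11S)-4,11-dimethyl-8-methylidenebicyclo[7.2.0]undec-4-en-11-yl]-3-[(2S)-2-methyloxiran-2-yl]prop-2-yn-1-one | C=C1CC/C=C(C)/CC[C@H]2[C@H]1C[C@]2(C)C(=O)C#C[C@@]1(C)CO1 | intermediate
30 | (2Z)-1-[(1S,4E,9R,11S)-4,11-dimethyl-8-methylidenebicyclo[7.2.0]undec-4-en-11-yl]-3-[(2S)-2-methyloxiran-2-yl]prop-2-en-1-one | C=C1CC/C=C(C)/CC[C@H]2[C@H]1C[C@]2(C)C(=O)/C=C\[C@@]1(C)CO1 | intermediate
31 | (2Z,4R)-1-[(1S,4E,9R,11S)-4,11-dimethyl-8-methylidenebicyclo[7.2.0]undec-4-en-11-yl]-4-hydroperoxy-5-hydroxy-4-methylpent-2-en-1-one | C=C1CC/C=C(C)/CC[C@H]2[C@H]1C[C@]2(C)C(=O)/C=C\[C@](C)(CO)OO | intermediate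
32 | (3R,6R)-3-[(1S,4E,9R,11S)-4,11-dimethyl-8-methylidenebicyclo[7.2.0]undec-4-en-11-yl]-6-(hydroxymethyl)-6-methyl-3,6-dihydro-1,2-dioxin-3-ol | C=C1CC/C=C(C)/CC[C@H]2[C@H]1C[C@]2(C)[C@@]1(O)C=C[C@](C)(CO)OO1 | intermediate
33 | (3R,6R)-3-[(1S,4S,5S,9R,11S)-4,5-epoxy-4,11-dimethyl-8-methylidenebicyclo[7.2.0]undecan-11-yl]-6-(hydroxymethyl)-6-methyl-3,6-dihydro-1,2-dioxin-3-ol | C=C1CC[C@@H]2O[C@@]2(C)CC[C@H]2[C@H]1C[C@]2(C)[C@@]1(O)C=C[C@](C)(CO)OO1 | target

**Step count**

Total steps: 23. Longest linear sequence: 21 (steps 1–16 and 19–23); the alkynyl epoxide branch is 2 steps (17–18).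

**Three steps most likely to fail**

Step 6 (the proposed new [2+2]). Risks are poor catalyst turnover, ene-type or sulfonyl-oxygen trapping of the C11 cation instead of ring closure, ynamide self-reaction, and insufficient enantioselectivity. The fallback uses known auxiliary-controlled keteniminium chemistry; it sets out from 8 and comes back at 11. The amide 1-[(2S,5S)-2,5-dimethylpyrrolidin-1-yl]ethan-1-one F1, made from the commercial C2-symmetric amine and acetyl chloride, is treated with Tf2O and 2,4,6-collidine in ClCH2CH2Cl to give the chiral keteniminium triflate F2. Heating F2 with 8 gives the stoichiometric thermal [2+2] adduct, the cyclobutaniminium triflate F3, with the same regiochemistry and alkene-suprafacial stereospecificity as in step 6. Aqueous NaHCO3 hydrolysis of F3 releases 11 and the recoverable amine. The auxiliary enantiomer is chosen to give (2R,3S)-11, and the minor enantiomer is removed by chromatography on a chiral phase if needed.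

Step 11 (B-alkyl Suzuki macrocyclisation). Risks are ring strain of the (E)-cyclononene, oligomerisation, protodeboronation and β-hydride elimination. The fallback changes the ring-closing bond construction to a chromium/nickel-mediated carbonyl addition; it sets out from 16 and comes back at 18. Hydroboration of 16 with 9-BBN (through 17) and oxidative work-up with NaBO3 gives the primary alcohol F4, and Dess–Martin oxidation gives the aldehyde F5. Nozaki–Hiyama–Kishi cyclisation of F5 (CrCl2, NiCl2 1 mol %, DMSO/THF, 2 mM) joins C5 to C6 with retention of the (E) geometry and gives the nine-membered allylic alcohol F6. Acetylation (Ac2O, pyridine, DMAP) gives the allylic acetate F7. Palladium-catalysed hydride reduction (Pd(PPh3)4, LiBHEt3, THF) delivers hydride to the less substituted allyl terminus C6 and returns 18.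

Step 22 (perhydrolysis and peroxyhemiketalisation). Risks are attack of the enone carbonyl oxygen on the epoxide (a dihydrofuran by-product), opening at the primary carbon, oxidation or acid rearrangement of the strained ring alkene, and partial loss of stereospecificity at the tertiary carbon. The fallback replaces epoxide opening by a singlet-oxygen ene reaction, at the cost of stereocontrol at the quaternary peroxide carbon; it sets out from 30 and comes back at 33. Dimethyldioxirane first epoxidises the ring alkene of 30 to give the bis-epoxide F8, so that singlet oxygen cannot attack C4=C5 later. SmI2 (THF/MeOH, −78 °C) reductively opens the γ,δ-epoxy enone of F8 to the (E)-δ-hydroxy-β,γ-unsaturated ketone F9. Schenck ene reaction of F9 (O2, visible light, tetraphenylporphyrin, CH2Cl2, −20 °C) removes a C13 hydrogen and places the hydroperoxide on the tertiary carbon, giving the (E)-γ-hydroperoxy enone F10 as both epimers at that carbon. Iodine-catalysed E/Z equilibration under visible light gives the (Z)-hydroperoxy enone F11, which is drained by spontaneous cyclisation to 33 and its epimer at the quaternary peroxide carbon F12; the two are separated by HPLC.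

**Further compounds**

F1 | step 6 | 1-[(2S,5S)-2,5-dimethylpyrrolidin-1-yl]ethan-1-one | CC(=O)N1[C@@H](C)CC[C@@H]1C
F2 | step 6 | (2S,5S)-1-ethenylidene-2,5-dimethylpyrrolidin-1-ium trifluoromethanesulfonate | C=C=[N+]1[C@@H](C)CC[C@@H]1C.[O-]S(=O)(=O)C(F)(F)F
F3 | step 6 | (2S,5S)-1-{(2R,3S)-3-[(tert-butyldiphenylsilyloxy)methyl]-2-[(E)-4-iodo-3-methylbut-3-en-1-yl]-3-methylcyclobutylidene}-2,5-dimethylpyrrolidin-1-ium trifluoromethanesulfonate | I/C=C(C)/CC[C@H]2C(=[N+]3[C@@H](C)CC[C@@H]3C)C[C@]2(C)CO[Si](c1ccccc1)(c1ccccc1)C(C)(C)C.[O-]S(=O)(=O)C(F)(F)F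
F4 | step 11 | 3-{(1R,2S,3S)-3-[(tert-butyldiphenylsilyloxy)methyl]-2-[(E)-4-iodo-3-methylbut-3-en-1-yl]-3-methylcyclobutyl}-3-(triethylsilyloxy)propan-1-ol | I/C=C(C)/CC[C@H]2[C@H](C(O[Si](CC)(CC)CC)CCO)C[C@]2(C)CO[Si](c1ccccc1)(c1ccccc1)C(C)(C)C
F5 | step 11 | 3-{(1R,2S,3S)-3-[(tert-butyldiphenylsilyloxy)methyl]-2-[(E)-4-iodo-3-methylbut-3-en-1-yl]-3-methylcyclobutyl}-3-(triethylsilyloxy)propanal | I/C=C(C)/CC[C@H]2[C@H](C(O[Si](CC)(CC)CC)CC=O)C[C@]2(C)CO[Si](c1ccccc1)(c1ccccc1)C(C)(C)C
F6 | step 11 | (1S,4E,9R,11S)-11-[(tert-butyldiphenylsilyloxy)methyl]-4,11-dimethyl-8-(triethylsilyloxy)bicyclo[7.2.0]undec-4-en-6-ol | CC[Si](CC)(CC)OC1CC(O)/C=C(C)/CC[C@H]2[C@H]1C[C@]2(C)CO[Si](c1ccccc1)(c1ccccc1)C(C)(C)C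
F7 | step 11 | (1S,4E,9R,11S)-11-[(tert-butyldiphenylsilyloxy)methyl]-4,11-dimethyl-8-(triethylsilyloxy)bicyclo[7.2.0]undec-4-en-6-yl acetate | CC[Si](CC)(CC)OC1CC(OC(C)=O)/C=C(C)/CC[C@H]2[C@H]1C[C@]2(C)CO[Si](c1ccccc1)(c1ccccc1)C(C)(C)C
F8 | step 22 | (2Z)-1-[(1S,4S,5S,9R,11S)-4,5-epoxy-4,11-dimethyl-8-methylidenebicyclo[7.2.0]undecan-11-yl]-3-[(2S)-2-methyloxiran-2-yl]prop-2-en-1-one | C=C1CC[C@@H]2O[C@@]2(C)CC[C@H]2[C@H]1C[C@]2(C)C(=O)/C=C\[C@@]1(C)CO1
F9 | step 22 | (3E)-1-[(1S,4S,5S,9R,11S)-4,5-epoxy-4,11-dimethyl-8-methylidenebicyclo[7.2.0]undecan-11-yl]-5-hydroxy-4-methylpent-3-en-1-one | C=C1CC[C@@H]2O[C@@]2(C)CC[C@H]2[C@H]1C[C@]2(C)C(=O)C/C=C(\C)CO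
F10 | step 22 | (2E)-1-[(1S,4S,5S,9R,11S)-4,5-epoxy-4,11-dimethyl-8-methylidenebicyclo[7.2.0]undecan-11-yl]-4-hydroperoxy-5-hydroxy-4-methylpent-2-en-1-one (both C4 epimers) | C=C1CC[C@@H]2O[C@@]2(C)CC[C@H]2[C@H]1C[C@]2(C)C(=O)/C=C/C(C)(CO)OO
F11 | step 22 | (2Z)-1-[(1S,4S,5S,9R,11S)-4,5-epoxy-4,11-dimethyl-8-methylidenebicyclo[7.2.0]undecan-11-yl]-4-hydroperoxy-5-hydroxy-4-methylpent-2-en-1-one (both C4 epimers) | C=C1CC[C@@H]2O[C@@]2(C)CC[C@H]2[C@H]1C[C@]2(C)C(=O)/C=C\C(C)(CO)OO
F12 | step 22 | (6S)-epimer of 33 at the quaternary peroxide carbon (hemiketal centre equilibrating) | C=C1CC[C@@H]2O[C@@]2(C)CC[C@H]2[C@H]1C[C@]2(C)C1(O)C=C[C@@](C)(CO)OO1
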